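Two questions stood before me for the flask with 20 mM of substrate and 21.0 mM of partner: at what level of by-product does its rate change order, and how much is left at 15 h?

| setting | teal | grey | violet | flask |
|---|---|---|---|---|
| substrate | 20 mM | 20 mM | 40 mM | 20 mM |
| partner | 10 mM | 42 mM | 21 mM | 21.0 mM |
| base | 2 mM | 2 mM | 2 mM | 2.00 mM |
| remark | run made earlier | run made earlier | run made earlier |  |
| time |  |  |  | 15 h |

| run | time / h | isomer of the product / % | substrate / % | target / % |
|---|---|---|---|---|
| teal | 1.00 | 0.7 | 97.1 | 3.6 |
| teal | 2.00 | 0.4 | 93.4 | 5.5 |
| teal | 3.00 | 0.7 | 91.6 | 7.7 |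
| teal | 6.00 | 3.8 | 82.9 | 14.6 |
| teal | 12.0 | 11.4 | 64.8 | 24.3 |
| grey | 2.50 | 3.7 | 49.3 | 46.8 |
| grey | 5.00 | 17.0 | 8.2 | 74.4 |
| grey | 8.00 | 30.7 | 1.0 | 67.4 |
| grey | 10.0 | 38.4 | 0 | 61.5 |
| grey | 12.0 | 43.7 | 0.1 | 56.6 |
| violet | 1.00 | 0.7 | 93.0 | 6.6 |
| violet | 2.00 | 1.3 | 81.9 | 17.4 |
| violet | 3.00 | 3.2 | 67.6 | 29.0 |
| violet | 6.00 | 11.2 | 50.3 | 38.5 |
| violet | 12.0 | 22.6 | 48.0 | 29.8 |

(each reading ± 0.3 percentage points)

- what was read earlier has a scatter of 0.3 percentage points, one standard deviation
- on the list of suspects stand: substrate + partner + by-product -> target + 2 by-product; substrate + partner -> target + by-product; base + by-product <-> salt; target <-> isomer of the product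

- the isomer of the product in the flask at 15 h, as a percentage of the substrate charged
- the substrate in the flask at 15 h, as a percentage of the substrate charged
- the target in the flask at 15 h, as a percentage of the substrate charged
- concentration of partner at 15 h, in mM

In the teal run 1.68 mM of substrate went in 3.00 h, less than the 2 mM of base that takes up by-product as salt. So free by-product stayed low, and rate over substrate times partner gave a plain constant of 0.00319 /mM/h.

In the violet run, between 2.00 h and 3.00 h, about 8.10 mM of by-product stood free, and the same quotient read 0.0176 /mM/h, larger than the plain constant. I took the excess as by-product speeding its own making (autocatalysis). Scaling it down gives 1.80 mM: the crossover level, the free by-product at which that route runs as fast as the plain one. The rate is then the plain rate times one plus by-product over crossover, second order below the crossover and third order above it.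

In this flask the base lasts about 1.49 h, and free by-product can climb to 18.0 mM, which is 10.0 times the crossover. The excess of partner over substrate, 1.00 mM, was far smaller than the substrate charged, so the two fall together. Holding by-product at that ceiling, which overstates it, leaves 1.89 mM of substrate, 9.45 %: my low mark.

The forecast gave 33 % isomer, 14 % substrate, above my low mark, 53 % target and 3.8 mM partner, with “the autocatalytic route is active”.

The flask gave 36.8 % isomer, 12.3 % substrate, 51.0 % target and 3.46 mM partner.

    substrate + partner + by-product → target + 2 by-product (k = 0.491 /M²/s)
    substrate + partner → target + by-product (k = 9.43 × 10⁻⁴ /M/s)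
    base + by-product ⇌ salt, settled at all times (K = 1.29 × 10⁵ /M)
    target ⇌ isomer of the product (K = 1.40, k = 2.43 × 10⁻⁵ /s)

At 15.0 h this flask held 15.5 mM of free by-product, 8.61 times the crossover, so by my reckoning the by-product route carried 89.6 % of the rate at that moment, and the partner's half-life by that step stood at 10 h. The same flask stopped at 4.0 h held 4.45 mM, 2.47 times the crossover, which puts that route's share of the rate at that moment at 71.2 %. That neighbour had 28.1 % target and 67.7 % substrate left.

(The numbers in the tables were generated by integration for substances that don't exist; noise was put on by code.)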